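The earlier runs and the new flask come from a simulation with made-up constants, and the scatter is random.

Left-handed product and left-handed substrate together cannot pass 50.0% of the charge unless right-handed substrate crosses over, yet in the cedar run they read 74.0% at 6.00 min. Two clocks therefore run in these flasks, and the new flask depends on how they stand to each other.

the same everywhere: left-handed substrate 0.20 M; right-handed substrate 0.20 M; added ligand 5.4 mM
- birch: partner 0.30 M; precatalyst 2 mM; run made earlier
- cedar: partner 1.2 M; precatalyst 2 mM; run made earlier
- flask: partner 0.600 M; precatalyst 2.0 mM; time 10 min

- birch (time / min: left-handed product / %, right-handed product / %, left-handed substrate / %): 0.667: 1, 0, 49; 1.33: 5, 0, 46; 2.50: 12, 0, 42; 4.00: 18, 2, 31; 8.00: 35, 4, 25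
- cedar (time / min: left-handed product / %, right-handed product / %, left-handed substrate / %): 0.667: 10, 0, 36; 2.00: 46, 1, 11; 4.00: 60, 8, 7; 6.00: 73, 6, 1; 8.00: 73, 5, 4

(standard deviation of a reading: 2 percentage points)

- free catalyst is single-handed; left-handed substrate and right-handed substrate are mirror images of each other, charged as a racemate, each of them at the stated concentration
- the earlier runs were read with a standard deviation of 2 percentage points
- an excess is the difference of the two amounts in percent of their sum
- an excess is below zero if the other one leads

- left-handed product and right-handed product together, in percent of the left-handed substrate and right-handed substrate charged together, at 10 min
- excess of left-handed product over right-handed product in the product at 10 min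
- whether the exchange between left-handed substrate and right-handed substrate keeps pace with the reaction: how far the product's excess at 10 min gets from its value without exchange to its value with instant exchange (above 80% keeps pace, below 20% hardly takes part, else lags behind)

The quicker clock is the use of left-handed substrate. Treated as pseudo-first-order, left-handed product gained per mean left-handed substrate reads 0.125 /min in birch and 1.15 /min in cedar. The flask's 0.600 M of partner is the geometric mean of their charges, so I take 0.379 /min, a half-life of 1.83 min.

Next comes exchange. Between 2.00 min and 6.00 min in cedar, the left-handed total gains on the mean gap between the two substrates at 0.170 /min, a forward half-life of 4.08 min, longer than that of use. Then comes the flask's 10 min, longer than both. Last stands right-handed product, 5% in cedar at 8.00 min with a scatter of 2 percentage points, too faint for me to read a selectivity.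

So left-handed substrate drains first and then lives on what crosses. Right-handed substrate falls too, since what crosses leaves it. With both constants held fixed, the ratio of left-handed over right-handed substrate stops moving where the exchange constant times one minus the squared ratio equals use times the ratio. That gives 0.383, the held ratio. It is 1 with instant exchange and zero without exchange. Lying between, it points to an exchange that lags; I put no number on the excess.

The forecast, on constants of its own, gives 68% of product, an excess of 82%, and an exchange that lags behind: “exchange gets about halfway”.

The flask gives 69.3% of product and an excess of 91.4%, 9.4 points above the forecast, and exchange lags behind at 67% of the way. Its selectivity factor is 40.3, so the rate constant of the right-handed step is 0.0248 of the left-handed one, against the forecast's 0.05. The two products form at a rate ratio of this factor times the substrate ratio, so product forming at the held ratio has an excess of 87.8% and product forming at a substrate ratio of 1 has 95.2%; the flask's accumulated product stands between them.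

    partner + free catalyst + left-handed substrate → free catalyst + left-handed product (k = 29.2 /M²/s)
    partner + free catalyst + right-handed substrate → free catalyst + right-handed product (k = 0.725 /M²/s)
    left-handed substrate ⇌ right-handed substrate (k = 0.00296 /s)
    free catalyst + added ligand ⇌ idle complex, settled at all times (K = 140 /M)
    2 free catalyst → spent catalyst (k = 3.69 /M/s)
    partner + precatalyst → free catalyst + spent reagent (k = 0.00791 /M/s)

In a neighbour flask with 0.15 M of partner, use extended from birch and cedar by their order is 0.0411 /min, the held ratio 0.886 and the excess of product forming at it 94.6%. That neighbour computes to an excess of 94.7% at 19.1% product, with left-handed over right-handed substrate at 0.883 after 10.0 min.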